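# Bisisorhapontigenin B by pyridazine–alkyne cycloaddition: a proposed enantioselective route

## Analysis of the target

- Bisisorhapontigenin B is a trans-2,3-diaryl-2,3-dihydrobenzofuran. A benzo ring (C3a, C4, C5, C6, C7, C7a) is fused to a dihydrofuran ring (O1, C2, C3). C2 carries a 4-hydroxy-3-methoxyphenyl group, C3 a 3,5-dihydroxyphenyl group, C4 a hydroxyl and C6 an (E)-4-hydroxy-3-methoxystyryl group.
- The only stereocentres are the adjacent C2 and C3, both S, with the two aryl groups trans; the alkene is E.
- The C2–O1 bond is a benzylic ether para to an oxygen substituent, so acid ionises it and can epimerise or open the ring. C3–H is doubly benzylic and β to O1, so strong base can open the ring by elimination.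
- The electron-rich stilbene excludes hydrogenolysis in the endgame and dislikes strong acid and oxidants. Five phenols must be masked, and two aryl methyl ethers must survive the unmasking.
- The synthesis is hard for two reasons. No resident chirality can relay the absolute configuration of C2 and C3. The benzo ring is 1,2,3,5-tetrasubstituted, with oxygen on C4 but carbon on C6, so its two meta positions must be told apart.
- The route rests on one feature: C7a and C3a, neighbours in the benzo ring, are bridged by exactly three atoms, O1–C2–C3. If C7a–C7–C6–C5 comes from a diene and C4–C3a from an alkyne, this bridge is the tether of an intramolecular cycloaddition. That cycloaddition can form the benzo ring in one regiochemistry only and closes the dihydrofuran ring at the same time.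
- A pyridazine is the right diene. It carries oxygen at the future C7a and an ester at the future C6, and its N=N unit leaves after the cycloaddition. A boron on the alkyne terminus marks C4 for oxygen.

## Retrosynthetic reasoning

**25 from 24.** The last disconnection removes five benzyl groups. Benzyl ethers are chosen because they survive organozinc reagents, alkoxide, heating to 160 °C, peroxide and hydride, and because they can be cleaved by a Lewis acid at low temperature without touching the methyl ethers. Hydrogenolysis is excluded once the stilbene is present.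

**24 from 19 and 22.** The stilbene C=C bond is cut. An olefination of aldehyde 19 with the benzylic phosphonate 22 joins the second isorhapontigenin half late and should give the E alkene. Phosphonate 22 comes in one operation from alcohol 20 through chloride 21.

**19 back to 15.** Aldehyde 19 follows from ester 17 by reduction to alcohol 18 and re-oxidation. The C4 benzyl ether of 17 comes from phenol 16, and 16 from arylboronate 15 by oxidation with retention of position. The ester on C6 and the boron on C4 are thus the two handles the ring-forming step must deliver, and they are meta to each other as required.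

**15 from 13 (key disconnection).** Bonds C3a–C7a and C4–C5 are cut and an N=N bridge is reinserted between C7a and C5, giving adduct 14 and, behind it, pyridazinyl ether 13.
- The cut is made here because it removes the benzo ring and the dihydrofuran ring in one stroke, and the O1–C2–C3 tether leaves no regiochemical choice.
- C2 and C3 are untouched saturated carbons in this step.
- The forward reaction needs only heat: cycloaddition of the alkynylboronate across the diazine, then loss of the diaza bridge.

**13 from 9 and 10.** The C–B bond is cut back to terminal alkyne 12. The heteroaryl C–O bond of 12 is cut to alkynol 9 and chloropyridazine 10, through alkoxide 11. Forming the ether at oxygen leaves the carbinol configuration alone. The boron goes on last because an alkynylboronate would not survive alkoxide.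

**9 from 5 and 6.** Desilylation relates 9 to silylalkyne 8. In 8 the bond between the carbinol carbon and the propargylic carbon (the future C2–C3 bond) is cut. An allenylzinc 7, made from propargylic mesylate 5, adds to aldehyde 6. This single C–C bond formation sets both stereocentres: the propargylic one by transfer from 5, the carbinol one by anti selectivity. The anti adduct maps onto the trans ring.

**5 from 1 and 2.** Mesylate 5 comes from propargylic alcohol 4. The C–C bond of 4 to the alkyne is cut to aldehyde 1 and alkyne 2 (through alkynylzinc 3) in a catalytic enantioselective alkynylation. This is the only step in which absolute configuration is created by a catalyst.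

## Alternatives that were turned down

**Alternative 1:** The benzo ring is closed last by cutting C6–C7.
- Precursor A1 is a trans-4,5-diaryl-2-methyl-4,5-dihydrofuran whose C3 carries a 1,3-diketone chain ending in the benzyl-protected styryl ketone.
- Forward step: strong base deprotonates the ring methyl group (the future C7), which the C4 carbonyl acidifies vinylogously through the enol-ether double bond. The dienolate adds to the styryl ketone carbon (C6). Dehydration and enolisation of the C4 ketone give A2, the target with four benzyl groups and a free C4 hydroxyl.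
- For it: ring formation delivers the C4 oxygen and the whole C6 styryl group at once, so one deprotection finishes the synthesis. On endgame length it is clearly stronger than the chosen route, which needs six operations after the ring is made.
- Against it: the C5 methylene between the two carbonyls is far more acidic than the methyl group. The diketonate forms first and deactivates the C6 carbonyl. The polyanion then needed is made under conditions where the doubly benzylic, allylic C3–H of A1 and conjugate addition to the enone both compete. A1 is also an electron-rich dihydrofuran that can aromatise to a furan, losing both stereocentres, and its enantioselective preparation is no shorter than that of the acyclic alcohol used here.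
- Comparison: the chosen strategy gives up the short endgame. In return its regiochemistry is enforced by a tether, not by competing enolate equilibria, and C2 and C3 are spectators.

**Alternative 2:** The O1–C2 bond is cut.
- Precursor A3 is the redox-active N-acyloxyphthalimide ester of a 2,3,3-triarylpropanoic acid. The aryl group that becomes the benzo ring is a 4-chloro-2,6-bis(methoxymethoxy)phenyl group.
- Forward step: an excited iridium photocatalyst reduces the ester, which fragments with decarboxylation to the C2 benzylic radical. The oxidised catalyst converts this into the para-alkoxybenzyl cation. An ortho acetal oxygen captures it, and loss of the acetal carbon gives A4.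
- For it: it uses the very property that makes C2–O1 labile. Only C3 has to be set beforehand, because C2 is regenerated under the control of C3. The two ortho oxygens are equivalent. The step runs at room temperature. A4 already carries the C4 oxygen and a C6 chloride for direct coupling with a styrene, so the endgame is shorter than here.
- Against it: C3 of A3 is a triarylmethane-type centre flanked by a 2,6-dioxygenated ring and is hard to set enantioselectively. The cation has an adjacent C3–H, and losing it gives a fully conjugated triarylethylene; this should compete strongly with capture by a weakly nucleophilic acetal oxygen. The trans preference is substrate control only. The remaining acetal must later be removed with acid next to the labile C2–O1 bond.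
- Comparison: it is stronger on mildness and endgame economy. The chosen strategy instead sets both centres in one reagent-controlled C–C bond formation and never passes through a cation at C2.

**Alternative 3:** The C3–C3a bond is cut by a ring contraction.
- Precursor A5 is a chiral-pool (2S)-flavanone protected as its 5-O-benzyl, 4'-O-benzyl, 7-O-triflate derivative.
- Forward step: a hypervalent aryl iodine diacetate with strong acid in an orthoformate attacks the enol ether of the C4 ketone at C3. Departure of the iodine triggers a 1,2-shift of ring carbon C4a from the carbonyl carbon to C3. This contracts the pyranone and gives A6, a trans-2-aryl-2,3-dihydrobenzofuran-3-carboxylate.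
- For it: the C2 stereocentre and the oxygenation at the future C4 and C6 come from a natural product. The chelated 5-hydroxyl differentiates the two ring oxygens for free, and the triflate is a ready handle for the styryl group. It reaches a functionalised dihydrobenzofuran in fewer steps than the chosen route.
- Against it: C3 of A6 carries an ester, not the 3,5-dihydroxyphenyl group. Exchanging carboxyl for aryl requires a late decarboxylative arylation through a C3 radical, whose diastereoselectivity rests on C2 alone. Flavanones racemise at C2 by reversible ring opening. The acidic, oxidising medium threatens the electron-rich guaiacyl ring and the benzylic C2–O1 bond. The triflate also makes the migrating ring less willing to shift.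
- Comparison: the hardest bond, C3–aryl, is left for the end. The chosen strategy makes that bond together with the C2 stereocentre at the start.

Key step: step 7

Assumption: (S,S)-ProPhenol is taken to deliver the R carbinol 4 from aldehyde 1; should the facial sense be the opposite, the (R,R)-ligand is used with no other change.

## Route

Step 1
Reactants: 1 3,5-bis(benzyloxy)benzaldehyde; 2 ethynyltrimethylsilane
Product: 4 (1R)-1-[3,5-bis(benzyloxy)phenyl]-3-(trimethylsilyl)prop-2-yn-1-ol, via methyl[(trimethylsilyl)ethynyl]zinc 3 (not isolated)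
Conditions: 2 (3 equiv), Me2Zn (3 equiv), (S,S)-ProPhenol (10 mol %), Ph3P=O (20 mol %), toluene, 0 °C, 1 h; then 1, 4 °C; aq NH4Cl
Reagents that add atoms: none
Why: Zinc–ProPhenol-catalysed enantioselective alkynylation of an aryl aldehyde: the dinuclear zinc complex holds the aldehyde and alkynylzinc 3 on neighbouring metal centres and delivers the alkynyl group to one carbonyl face, which sets the carbinol centre of 4 as R under catalyst control. Aromatic aldehydes without α-hydrogens are the best substrate class for this addition.

Step 2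
Reactants: 4 (1R)-1-[3,5-bis(benzyloxy)phenyl]-3-(trimethylsilyl)prop-2-yn-1-ol
Product: 5 (1R)-1-[3,5-bis(benzyloxy)phenyl]-3-(trimethylsilyl)prop-2-yn-1-yl methanesulfonate
Conditions: MsCl (1.3 equiv), Et3N (1.6 equiv), CH2Cl2, −78 → −40 °C; cold aqueous work-up, used crude at once
Reagents that add atoms: methanesulfonyl chloride, CS(=O)(=O)Cl
Why: Sulfonylation at oxygen leaves the C–O bond and so the configuration untouched. The two meta benzyloxy groups give no resonance stabilisation to a benzylic cation, so 5 should last long enough at low temperature to be used directly.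

Step 3
Reactants: 5 (1R)-1-[3,5-bis(benzyloxy)phenyl]-3-(trimethylsilyl)prop-2-yn-1-yl methanesulfonate; 6 4-(benzyloxy)-3-methoxybenzaldehyde (O-benzylvanillin)
Product: 8 (1S,2S)-1-[4-(benzyloxy)-3-methoxyphenyl]-2-[3,5-bis(benzyloxy)phenyl]-4-(trimethylsilyl)but-3-yn-1-ol, via allenylzinc reagent 7 (not isolated)
Conditions: Pd(OAc)2 (5 mol %), PPh3 (5 mol %), Et2Zn (3 equiv), THF, −78 → −20 °C; aq NH4Cl
Reagents that add atoms: none
Why: Palladium-catalysed, zinc-mediated umpolung of a propargylic mesylate (allenylzinc addition to an aldehyde): zerovalent palladium displaces the mesylate anti in an SN2' sense, transmetallation gives the axially chiral allenylzinc 7, and 7 adds to 6 through a cyclic SE2' transition state on the zinc-bearing face. The net inversion at the propargylic carbon turns the R centre of 5 into the S centre that becomes C3, and the cyclic transition state keeps the aldehyde aryl group away from the allene aryl group, so the new carbinol centre (the future C2) is set S, anti to it, by chirality transfer from the allene axis.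

Step 4
Reactants: 8 (1S,2S)-1-[4-(benzyloxy)-3-methoxyphenyl]-2-[3,5-bis(benzyloxy)phenyl]-4-(trimethylsilyl)but-3-yn-1-ol
Product: 9 (1S,2R)-1-[4-(benzyloxy)-3-methoxyphenyl]-2-[3,5-bis(benzyloxy)phenyl]but-3-yn-1-ol
Conditions: K2CO3 (0.5 equiv), MeOH/THF, rt
Reagents that add atoms: none
Why: Base-catalysed methanolysis of the alkynyl C–Si bond (protodesilylation), done before the base-sensitive heteroaryl ether exists; carbonate is too weak to epimerise either centre. The C2 descriptor changes from S to R only because ethynyl ranks below aryl; the spatial arrangement is unchanged.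

Step 5
Reactants: 9 (1S,2R)-1-[4-(benzyloxy)-3-methoxyphenyl]-2-[3,5-bis(benzyloxy)phenyl]but-3-yn-1-ol; 10 methyl 6-chloropyridazine-4-carboxylate
Product: 12 methyl 6-{[(1S,2R)-1-[4-(benzyloxy)-3-methoxyphenyl]-2-[3,5-bis(benzyloxy)phenyl]but-3-yn-1-yl]oxy}pyridazine-4-carboxylate, via sodium alkoxide 11 (not isolated)
Conditions: NaH (0.98 equiv), THF, 0 °C, 20 min; then 10 (1.3 equiv), 0 °C → rt
Reagents that add atoms: none
Why: Nucleophilic aromatic substitution (addition–elimination) at the chlorine-bearing carbon next to ring nitrogen of an ester-activated diazine; the new bond is made at oxygen, so the carbinol configuration is retained. Alkoxide 11 is preformed with a slight deficit of hydride and met cold with excess 10, so that ester exchange and elimination across the acidic propargylic C–H should not compete and the alkyne C–H is left alone.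

Step 6
Reactants: 12 methyl 6-{[(1S,2R)-1-[4-(benzyloxy)-3-methoxyphenyl]-2-[3,5-bis(benzyloxy)phenyl]but-3-yn-1-yl]oxy}pyridazine-4-carboxylate
Product: 13 methyl 6-{[(1S,2S)-1-[4-(benzyloxy)-3-methoxyphenyl]-2-[3,5-bis(benzyloxy)phenyl]-4-(4,4,5,5-tetramethyl-1,3,2-dioxaborolan-2-yl)but-3-yn-1-yl]oxy}pyridazine-4-carboxylate
Conditions: pinacolborane (1.1 equiv), (CAAC)CuOTf (2.5 mol %; CAAC = cyclic (alkyl)(amino)carbene), Et3N (5 mol %), benzene, rt; filtered through Celite under argon, concentrated, used crude
Reagents that add atoms: pinacolborane, [H]B1OC(C)(C)C(C)(C)O1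
Why: Copper-catalysed dehydrogenative C–H borylation of a terminal alkyne: a monovalent copper acetylide formed with catalytic amine is borylated by pinacolborane, and the copper hydride left behind releases H2 on protonolysis, so no stoichiometric base meets the ester, the diazine or the acidic propargylic position. The descriptor of C2 returns to S because the borylethynyl group outranks aryl.

Step 7
Reactants: 13 methyl 6-{[(1S,2S)-1-[4-(benzyloxy)-3-methoxyphenyl]-2-[3,5-bis(benzyloxy)phenyl]-4-(4,4,5,5-tetramethyl-1,3,2-dioxaborolan-2-yl)but-3-yn-1-yl]oxy}pyridazine-4-carboxylate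
Product: 15 methyl (2S,3S)-2-[4-(benzyloxy)-3-methoxyphenyl]-3-[3,5-bis(benzyloxy)phenyl]-4-(4,4,5,5-tetramethyl-1,3,2-dioxaborolan-2-yl)-2,3-dihydro-1-benzofuran-6-carboxylate, via diazabicyclooctatriene adduct 14 (not isolated)
Conditions: 1,2-dichlorobenzene (0.01 M, degassed, dry), activated 4 Å molecular sieves, 160 °C, sealed tube, argon
Reagents that add atoms: none
Why: Intramolecular inverse-electron-demand Diels–Alder reaction followed by retro-Diels–Alder loss of N2: the tethered alkyne adds across the two carbon termini of the ester-lowered diazadiene (the oxygen-bearing carbon and the CH para to it) to give bridged adduct 14, whose N=N bridge is expelled to aromatise the new ring. The closest known reaction type is the thermal cyclisation of alkyne-tethered 3-alkoxypyridazines to 2,3-dihydrobenzofurans, together with cycloadditions of alkynylboronates with azines and 2-pyranones that give arylboronates. The benzo ring closes by the cycloaddition–cycloreversion pair (bonds C3a–C7a and C4–C5), and the dihydrofuran ring closes in the same event as a five-membered ring, exo with respect to the alkyne, because the three-atom O1–C2–C3 tether lets only the inner alkyne carbon reach the oxygen-bearing diene terminus. No stereocentre is created in 15: the bridgehead centres of 14, formed on either face, vanish with the nitrogen, and C2 and C3 are saturated carbons outside the pericyclic array, so their configuration is carried over. Regioselectivity is therefore fixed by the tether, which puts boron on C4 and the ester on C6. The selectivity that has to be won is chemoselectivity: cycloaddition must outrun loss of the heteroaryloxy group from the benzylic C2 and protodeboronation of the alkyne. The ester lowers the diene LUMO, the anti arrangement of the two aryl groups lets the reactive gauche rotamer form without aryl–aryl eclipsing and leads straight to the trans ring, and a dry, aprotic, non-ionising, acid-free medium at high dilution gives the benzylic C2–O bond no path to ionise.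

Step 8
Reactants: 15 methyl (2S,3S)-2-[4-(benzyloxy)-3-methoxyphenyl]-3-[3,5-bis(benzyloxy)phenyl]-4-(4,4,5,5-tetramethyl-1,3,2-dioxaborolan-2-yl)-2,3-dihydro-1-benzofuran-6-carboxylate
Product: 16 methyl (2S,3S)-2-[4-(benzyloxy)-3-methoxyphenyl]-3-[3,5-bis(benzyloxy)phenyl]-4-hydroxy-2,3-dihydro-1-benzofuran-6-carboxylate
Conditions: 30% aq H2O2, 1 M aq NaOH (1.1 equiv), THF, 0 °C, 30 min
Reagents that add atoms: hydrogen peroxide, OO
Why: Oxidation of an arylboronate by hydroperoxide: the aryl group migrates from boron to oxygen with retention of position, which places the hydroxyl exactly on C4. Short exposure at 0 °C should spare the methyl ester.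

Step 9
Reactants: 16 methyl (2S,3S)-2-[4-(benzyloxy)-3-methoxyphenyl]-3-[3,5-bis(benzyloxy)phenyl]-4-hydroxy-2,3-dihydro-1-benzofuran-6-carboxylate
Product: 17 methyl (2S,3S)-4-(benzyloxy)-2-[4-(benzyloxy)-3-methoxyphenyl]-3-[3,5-bis(benzyloxy)phenyl]-2,3-dihydro-1-benzofuran-6-carboxylate
Conditions: BnBr (1.2 equiv), K2CO3 (2 equiv), DMF, rt
Reagents that add atoms: benzyl bromide, BrCc1ccccc1
Why: Williamson etherification of the phenoxide; carbonate is too weak a base to touch C3–H. The fifth benzyl group matches the others, so one final deprotection suffices.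

Step 10
Reactants: 17 methyl (2S,3S)-4-(benzyloxy)-2-[4-(benzyloxy)-3-methoxyphenyl]-3-[3,5-bis(benzyloxy)phenyl]-2,3-dihydro-1-benzofuran-6-carboxylate
Product: 18 {(2S,3S)-4-(benzyloxy)-2-[4-(benzyloxy)-3-methoxyphenyl]-3-[3,5-bis(benzyloxy)phenyl]-2,3-dihydro-1-benzofuran-6-yl}methanol
Conditions: i-Bu2AlH (2.5 equiv), CH2Cl2, −78 → 0 °C; aq potassium sodium tartrate
Reagents that add atoms: none
Why: Hydride reduction of an aryl ester to the benzylic alcohol; aryl ethers and the dihydrofuran ring are inert to the aluminium hydride at low temperature.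

Step 11
Reactants: 18 {(2S,3S)-4-(benzyloxy)-2-[4-(benzyloxy)-3-methoxyphenyl]-3-[3,5-bis(benzyloxy)phenyl]-2,3-dihydro-1-benzofuran-6-yl}methanol
Product: 19 (2S,3S)-4-(benzyloxy)-2-[4-(benzyloxy)-3-methoxyphenyl]-3-[3,5-bis(benzyloxy)phenyl]-2,3-dihydro-1-benzofuran-6-carbaldehyde
Conditions: activated MnO2 (15 equiv), CH2Cl2, rt
Reagents that add atoms: none
Why: Heterogeneous oxidation of a benzylic alcohol by MnO2 stops at the aldehyde and runs under neutral conditions, which protects the acid-labile C2–O1 bond.

Step 12
Reactants: 20 [4-(benzyloxy)-3-methoxyphenyl]methanol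
Product: 22 diethyl {[4-(benzyloxy)-3-methoxyphenyl]methyl}phosphonate, via benzyl chloride 21 (not isolated)
Conditions: SOCl2 (1.2 equiv), CH2Cl2, 0 °C → rt; concentrate; P(OEt)3 (3 equiv), neat, 130 °C
Reagents that add atoms: triethyl phosphite, CCOP(OCC)OCC
Why: Chlorination of an electron-rich benzylic alcohol followed by Michaelis–Arbuzov reaction of crude chloride 21 with triethyl phosphite.

Step 13
Reactants: 19 (2S,3S)-4-(benzyloxy)-2-[4-(benzyloxy)-3-methoxyphenyl]-3-[3,5-bis(benzyloxy)phenyl]-2,3-dihydro-1-benzofuran-6-carbaldehyde; 22 diethyl {[4-(benzyloxy)-3-methoxyphenyl]methyl}phosphonate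
Product: 24 (2S,3S)-4-(benzyloxy)-2-[4-(benzyloxy)-3-methoxyphenyl]-6-{(E)-2-[4-(benzyloxy)-3-methoxyphenyl]ethenyl}-3-[3,5-bis(benzyloxy)phenyl]-2,3-dihydro-1-benzofuran (penta-O-benzyl bisisorhapontigenin B), via potassium phosphonate carbanion 23 (not isolated)
Conditions: 22 (1.3 equiv), KOtBu (1.2 equiv), THF, 0 °C, 30 min; then 19, −40 → 0 °C
Reagents that add atoms: none
Why: Horner–Wadsworth–Emmons olefination with an aryl-stabilised phosphonate carbanion, which gives the E stilbene through the thermodynamically preferred elimination. Carbanion 23 is preformed with a deficit of base and the aldehyde added cold, so that C3–H, acidified by the para formyl group, should not be deprotonated (which would open the ring by β-elimination of O1).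

Step 14
Reactants: 24 penta-O-benzyl bisisorhapontigenin B
Product: 25 bisisorhapontigenin B, (2S,3S)-3-(3,5-dihydroxyphenyl)-2-(4-hydroxy-3-methoxyphenyl)-6-[(E)-2-(4-hydroxy-3-methoxyphenyl)ethenyl]-2,3-dihydro-1-benzofuran-4-ol
Conditions: BCl3 (1 M in CH2Cl2, 10 equiv), pentamethylbenzene (15 equiv), CH2Cl2, −78 °C; MeOH quench at −78 °C
Reagents that add atoms: none
Why: Lewis-acid cleavage of aryl benzyl ethers with pentamethylbenzene as a non-basic benzyl cation scavenger. At −78 °C the aryl methyl ethers and the alkene should be left alone, and the short cold exposure should keep the C2–O1 bond, and so the trans configuration, intact.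

## Compound list

1 | 3,5-bis(benzyloxy)benzaldehyde | O=Cc1cc(OCc2ccccc2)cc(OCc2ccccc2)c1 | starting material
2 | ethynyltrimethylsilane | C#C[Si](C)(C)C | starting material
3 | methyl[(trimethylsilyl)ethynyl]zinc | C[Zn]C#C[Si](C)(C)C | intermediate
4 | (1R)-1-[3,5-bis(benzyloxy)phenyl]-3-(trimethylsilyl)prop-2-yn-1-ol | O[C@@H](C#C[Si](C)(C)C)c1cc(OCc2ccccc2)cc(OCc2ccccc2)c1 | intermediate
5 | (1R)-1-[3,5-bis(benzyloxy)phenyl]-3-(trimethylsilyl)prop-2-yn-1-yl methanesulfonate | CS(=O)(=O)O[C@@H](C#C[Si](C)(C)C)c1cc(OCc2ccccc2)cc(OCc2ccccc2)c1 | intermediate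
6 | 4-(benzyloxy)-3-methoxybenzaldehyde (O-benzylvanillin) | COc1cc(C=O)ccc1OCc1ccccc1 | starting material
7 | ethyl{(Sa)-3-[3,5-bis(benzyloxy)phenyl]-1-(trimethylsilyl)propa-1,2-dien-1-yl}zinc | [H]C(c1cc(OCc2ccccc2)cc(OCc2ccccc2)c1)=[C@@]=C([Zn]CC)[Si](C)(C)C | intermediate
8 | (1S,2S)-1-[4-(benzyloxy)-3-methoxyphenyl]-2-[3,5-bis(benzyloxy)phenyl]-4-(trimethylsilyl)but-3-yn-1-ol (anti) | O[C@H](c1ccc(OCc2ccccc2)c(OC)c1)[C@H](C#C[Si](C)(C)C)c1cc(OCc2ccccc2)cc(OCc2ccccc2)c1 | intermediate
9 | (1S,2R)-1-[4-(benzyloxy)-3-methoxyphenyl]-2-[3,5-bis(benzyloxy)phenyl]but-3-yn-1-ol | O[C@H](c1ccc(OCc2ccccc2)c(OC)c1)[C@H](C#C)c1cc(OCc2ccccc2)cc(OCc2ccccc2)c1 | intermediate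
10 | methyl 6-chloropyridazine-4-carboxylate | COC(=O)c1cnnc(Cl)c1 | starting material
11 | sodium (1S,2R)-1-[4-(benzyloxy)-3-methoxyphenyl]-2-[3,5-bis(benzyloxy)phenyl]but-3-yn-1-olate | [Na+].[O-][C@H](c1ccc(OCc2ccccc2)c(OC)c1)[C@H](C#C)c1cc(OCc2ccccc2)cc(OCc2ccccc2)c1 | intermediate
12 | methyl 6-{[(1S,2R)-1-[4-(benzyloxy)-3-methoxyphenyl]-2-[3,5-bis(benzyloxy)phenyl]but-3-yn-1-yl]oxy}pyridazine-4-carboxylate | COC(=O)c1cnnc(O[C@H](c2ccc(OCc3ccccc3)c(OC)c2)[C@H](C#C)c2cc(OCc3ccccc3)cc(OCc3ccccc3)c2)c1 | intermediate
13 | methyl 6-{[(1S,2S)-1-[4-(benzyloxy)-3-methoxyphenyl]-2-[3,5-bis(benzyloxy)phenyl]-4-(4,4,5,5-tetramethyl-1,3,2-dioxaborolan-2-yl)but-3-yn-1-yl]oxy}pyridazine-4-carboxylate | COC(=O)c1cnnc(O[C@H](c2ccc(OCc3ccccc3)c(OC)c2)[C@H](C#CB2OC(C)(C)C(C)(C)O2)c2cc(OCc3ccccc3)cc(OCc3ccccc3)c2)c1 | intermediate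
14 | bridged [4+2] adduct: 2,3-diazabicyclo[2.2.2]octa-2,5,7-triene whose N=N bridge spans the future C7a and C5, with C2 and C3 as in 13 and the bridgeheads formed on either face | COC(=O)C1=CC23N=NC1C(B4OC(C)(C)C(C)(C)O4)=C2[C@H](c2cc(OCc4ccccc4)cc(OCc4ccccc4)c2)[C@@H](c2ccc(OCc4ccccc4)c(OC)c2)O3 | intermediate
15 | methyl (2S,3S)-2-[4-(benzyloxy)-3-methoxyphenyl]-3-[3,5-bis(benzyloxy)phenyl]-4-(4,4,5,5-tetramethyl-1,3,2-dioxaborolan-2-yl)-2,3-dihydro-1-benzofuran-6-carboxylate | COC(=O)c1cc(B2OC(C)(C)C(C)(C)O2)c2c(c1)O[C@H](c1ccc(OCc3ccccc3)c(OC)c1)[C@H]2c1cc(OCc3ccccc3)cc(OCc3ccccc3)c1 | intermediate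
16 | methyl (2S,3S)-2-[4-(benzyloxy)-3-methoxyphenyl]-3-[3,5-bis(benzyloxy)phenyl]-4-hydroxy-2,3-dihydro-1-benzofuran-6-carboxylate | COC(=O)c1cc(O)c2c(c1)O[C@H](c1ccc(OCc3ccccc3)c(OC)c1)[C@H]2c1cc(OCc3ccccc3)cc(OCc3ccccc3)c1 | intermediate
17 | methyl (2S,3S)-4-(benzyloxy)-2-[4-(benzyloxy)-3-methoxyphenyl]-3-[3,5-bis(benzyloxy)phenyl]-2,3-dihydro-1-benzofuran-6-carboxylate | COC(=O)c1cc(OCc2ccccc2)c2c(c1)O[C@H](c1ccc(OCc3ccccc3)c(OC)c1)[C@H]2c1cc(OCc3ccccc3)cc(OCc3ccccc3)c1 | intermediate
18 | {(2S,3S)-4-(benzyloxy)-2-[4-(benzyloxy)-3-methoxyphenyl]-3-[3,5-bis(benzyloxy)phenyl]-2,3-dihydro-1-benzofuran-6-yl}methanol | OCc1cc(OCc2ccccc2)c2c(c1)O[C@H](c1ccc(OCc3ccccc3)c(OC)c1)[C@H]2c1cc(OCc3ccccc3)cc(OCc3ccccc3)c1 | intermediate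
19 | (2S,3S)-4-(benzyloxy)-2-[4-(benzyloxy)-3-methoxyphenyl]-3-[3,5-bis(benzyloxy)phenyl]-2,3-dihydro-1-benzofuran-6-carbaldehyde | O=Cc1cc(OCc2ccccc2)c2c(c1)O[C@H](c1ccc(OCc3ccccc3)c(OC)c1)[C@H]2c1cc(OCc3ccccc3)cc(OCc3ccccc3)c1 | intermediate
20 | [4-(benzyloxy)-3-methoxyphenyl]methanol | COc1cc(CO)ccc1OCc1ccccc1 | starting material
21 | 1-(benzyloxy)-4-(chloromethyl)-2-methoxybenzene | COc1cc(CCl)ccc1OCc1ccccc1 | intermediate
22 | diethyl {[4-(benzyloxy)-3-methoxyphenyl]methyl}phosphonate | CCOP(=O)(OCC)Cc1ccc(OCc2ccccc2)c(OC)c1 | intermediate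
23 | potassium salt of the benzylic carbanion of 22 | [K+].CCOP(=O)(OCC)[CH-]c1ccc(OCc2ccccc2)c(OC)c1 | intermediate
24 | (2S,3S)-4-(benzyloxy)-2-[4-(benzyloxy)-3-methoxyphenyl]-6-{(E)-2-[4-(benzyloxy)-3-methoxyphenyl]ethenyl}-3-[3,5-bis(benzyloxy)phenyl]-2,3-dihydro-1-benzofuran | COc1cc(/C=C/c2cc(OCc3ccccc3)c3c(c2)O[C@H](c2ccc(OCc4ccccc4)c(OC)c2)[C@H]3c2cc(OCc4ccccc4)cc(OCc4ccccc4)c2)ccc1OCc1ccccc1 | intermediate
25 | bisisorhapontigenin B, (2S,3S)-3-(3,5-dihydroxyphenyl)-2-(4-hydroxy-3-methoxyphenyl)-6-[(E)-2-(4-hydroxy-3-methoxyphenyl)ethenyl]-2,3-dihydro-1-benzofuran-4-ol | COc1cc(/C=C/c2cc(O)c3c(c2)O[C@H](c2ccc(O)c(OC)c2)[C@H]3c2cc(O)cc(O)c2)ccc1O | target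

## Step count and least certain steps

Total step count: 14. Longest linear sequence: 13 steps (steps 1 to 11, 13 and 14, from aldehyde 1); step 12 is a one-operation side branch.

**Step 7 (key step).**
- Risk: the cycloaddition may be too slow at the temperature the benzylic C2–O bond tolerates, so that loss of the heteroaryloxy group by ionisation or elimination across the propargylic C–H overtakes ring formation. The three-coordinate boron makes the alkyne slightly electron-poor, a mismatch with the electron-poor diene. Traces of water can also cause protodeboronation before the rings close.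
- Fallback: it sets out from 13 and returns at 16. Aqueous KHF2 in methanol followed by cation exchange with n-Bu4NOH should convert 13 into the tetrabutylammonium alkynyltrifluoroborate F1. Its four-coordinate boron makes the alkyne a donor-substituted, hydrolytically robust dienophile that dissolves in 1,2-dichlorobenzene. Heating F1 as in step 7 should give the tetrabutylammonium aryltrifluoroborate F2, which KHSO5 in aqueous acetone oxidises to phenol 16.

**Step 6.**
- Risk: the copper hydride–pinacolborane pair may reduce or hydroborate the electron-poor diazine or the ester, the diazine nitrogens may inhibit the catalyst, and the alkynylboronate may hydrolyse on handling.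
- Fallback: it sets out from 12 and returns at 15, using a halogen in place of boron as the marker. NBS (1.05 equiv) with catalytic AgNO3 in acetone at 0 °C should give the chromatographable 1-bromoalkyne F3. Heating F3 under the conditions of step 7 should give the 4-bromo-2,3-dihydrobenzofuran ester F4. Miyaura borylation of F4 (Pd(dppf)Cl2, B2pin2, KOAc, dioxane, 90 °C) leads to 15.

**Step 3.**
- Risk: an aryl group at the allene terminus may speed up racemisation of the allenylzinc by metallotropic shift through a benzylic zinc species. Anti selectivity may erode with an aromatic aldehyde, and the benzylic mesylate may decompose before oxidative addition.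
- Fallback: it sets out from 4 (with 6) and returns at 8, replacing the zinc reagent by an isolable, configurationally stable boron reagent. Methyl chloroformate and pyridine convert 4 into the propargylic methyl carbonate F5. Copper-catalysed anti-SN2' borylation (CuCl, NaOtBu and Xantphos in catalytic amounts, B2pin2, THF) should give the allenylboronate F6 with the same axial sense as 7. Warming F6 with 6 in toluene should give, through a closed transition state and after aqueous work-up, the anti alcohol 8.

**Step 5.**
- Risk: the alkoxide may exchange with the methyl ester and release methoxide, which would consume 10. The product may lose the heteroaryloxy group by base-induced elimination across the acidic propargylic C–H.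
- Fallback: it sets out from 10 and 9 and returns at 12, removing the competing electrophile. LiOH in THF/water at 0 °C hydrolyses 10 to 6-chloropyridazine-4-carboxylic acid F7. The substitution is then run on its carboxylate with 9 and NaH (2.1 equiv) in DMF at 40 °C to give the ether acid F8. (Trimethylsilyl)diazomethane in methanol/toluene re-forms the methyl ester 12.

**Step 14.**
- Risk: Lewis-acid ionisation of the C2–O1 bond, followed by ring opening, epimerisation or capture of the cation by the scavenger. Partial demethylation next to the freed phenols and addition of HCl to the electron-rich stilbene are also possible.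
- Fallback: it sets out from 17 and 22 and returns at 25, exchanging the benzyl groups for silyl groups before the alkene exists.
  - Hydrogenolysis of 17 (H2, Pd/C, ethyl acetate, stopped after four equivalents of hydrogen) gives the tetraphenol ester F9.
  - TBSCl and imidazole give the tetrasilyl ester F10.
  - i-Bu2AlH gives alcohol F11, and MnO2 gives aldehyde F12.
  - Hydrogenolysis of 22 gives the hydroxy phosphonate F13, which is silylated to the silyloxy phosphonate F14.
  - Olefination of F12 with the anion of F14 (NaHMDS, THF, −40 → 0 °C) gives the pentasilyl stilbene F15.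
  - n-Bu4NF buffered with acetic acid at 0 °C releases 25 without any Lewis acid.

## Further compounds

F1 | step 7 | tetrabutylammonium alkynyltrifluoroborate corresponding to 13 (trifluoroborate in place of the pinacol boronate) | CCCC[N+](CCCC)(CCCC)CCCC.COC(=O)c1cnnc(O[C@H](c2ccc(OCc3ccccc3)c(OC)c2)[C@H](C#C[B-](F)(F)F)c2cc(OCc3ccccc3)cc(OCc3ccccc3)c2)c1
F2 | step 7 | tetrabutylammonium aryltrifluoroborate corresponding to 15 (trifluoroborate on C4) | CCCC[N+](CCCC)(CCCC)CCCC.COC(=O)c1cc([B-](F)(F)F)c2c(c1)O[C@H](c1ccc(OCc3ccccc3)c(OC)c1)[C@H]2c1cc(OCc3ccccc3)cc(OCc3ccccc3)c1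
F3 | step 6 | methyl 6-{[(1S,2S)-1-[4-(benzyloxy)-3-methoxyphenyl]-2-[3,5-bis(benzyloxy)phenyl]-4-bromobut-3-yn-1-yl]oxy}pyridazine-4-carboxylate | COC(=O)c1cnnc(O[C@H](c2ccc(OCc3ccccc3)c(OC)c2)[C@H](C#CBr)c2cc(OCc3ccccc3)cc(OCc3ccccc3)c2)c1
F4 | step 6 | methyl (2S,3S)-2-[4-(benzyloxy)-3-methoxyphenyl]-3-[3,5-bis(benzyloxy)phenyl]-4-bromo-2,3-dihydro-1-benzofuran-6-carboxylate | COC(=O)c1cc(Br)c2c(c1)O[C@H](c1ccc(OCc3ccccc3)c(OC)c1)[C@H]2c1cc(OCc3ccccc3)cc(OCc3ccccc3)c1
F5 | step 3 | (1R)-1-[3,5-bis(benzyloxy)phenyl]-3-(trimethylsilyl)prop-2-yn-1-yl methyl carbonate | COC(=O)O[C@@H](C#C[Si](C)(C)C)c1cc(OCc2ccccc2)cc(OCc2ccccc2)c1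
F6 | step 3 | (Ra)-2-{3-[3,5-bis(benzyloxy)phenyl]-1-(trimethylsilyl)propa-1,2-dien-1-yl}-4,4,5,5-tetramethyl-1,3,2-dioxaborolane | [H]C(c1cc(OCc2ccccc2)cc(OCc2ccccc2)c1)=[C@@]=C(B1OC(C)(C)C(C)(C)O1)[Si](C)(C)C
F7 | step 5 | 6-chloropyridazine-4-carboxylic acid | OC(=O)c1cnnc(Cl)c1
F8 | step 5 | 6-{[(1S,2R)-1-[4-(benzyloxy)-3-methoxyphenyl]-2-[3,5-bis(benzyloxy)phenyl]but-3-yn-1-yl]oxy}pyridazine-4-carboxylic acid | OC(=O)c1cnnc(O[C@H](c2ccc(OCc3ccccc3)c(OC)c2)[C@H](C#C)c2cc(OCc3ccccc3)cc(OCc3ccccc3)c2)c1
F9 | step 14 | methyl (2S,3S)-3-(3,5-dihydroxyphenyl)-4-hydroxy-2-(4-hydroxy-3-methoxyphenyl)-2,3-dihydro-1-benzofuran-6-carboxylate | COC(=O)c1cc(O)c2c(c1)O[C@H](c1ccc(O)c(OC)c1)[C@H]2c1cc(O)cc(O)c1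
F10 | step 14 | tetrakis(tert-butyldimethylsilyl) ether of F9 | COC(=O)c1cc(O[Si](C)(C)C(C)(C)C)c2c(c1)O[C@H](c1ccc(O[Si](C)(C)C(C)(C)C)c(OC)c1)[C@H]2c1cc(O[Si](C)(C)C(C)(C)C)cc(O[Si](C)(C)C(C)(C)C)c1
F11 | step 14 | tetrasilyl benzylic alcohol from F10 | OCc1cc(O[Si](C)(C)C(C)(C)C)c2c(c1)O[C@H](c1ccc(O[Si](C)(C)C(C)(C)C)c(OC)c1)[C@H]2c1cc(O[Si](C)(C)C(C)(C)C)cc(O[Si](C)(C)C(C)(C)C)c1
F12 | step 14 | tetrasilyl 6-carbaldehyde from F11 | O=Cc1cc(O[Si](C)(C)C(C)(C)C)c2c(c1)O[C@H](c1ccc(O[Si](C)(C)C(C)(C)C)c(OC)c1)[C@H]2c1cc(O[Si](C)(C)C(C)(C)C)cc(O[Si](C)(C)C(C)(C)C)c1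
F13 | step 14 | diethyl [(4-hydroxy-3-methoxyphenyl)methyl]phosphonate | CCOP(=O)(OCC)Cc1ccc(O)c(OC)c1
F14 | step 14 | diethyl {[4-(tert-butyldimethylsilyloxy)-3-methoxyphenyl]methyl}phosphonate | CCOP(=O)(OCC)Cc1ccc(O[Si](C)(C)C(C)(C)C)c(OC)c1
F15 | step 14 | pentakis(tert-butyldimethylsilyl) ether of bisisorhapontigenin B | COc1cc(/C=C/c2cc(O[Si](C)(C)C(C)(C)C)c3c(c2)O[C@H](c2ccc(O[Si](C)(C)C(C)(C)C)c(OC)c2)[C@H]3c2cc(O[Si](C)(C)C(C)(C)C)cc(O[Si](C)(C)C(C)(C)C)c2)ccc1O[Si](C)(C)C(C)(C)C
A1 | alternative 1 | trans-4,5-diaryl-2-methyl-4,5-dihydrofuran with a C3 1,3-diketone chain ending in the benzyl-protected styryl ketone (ring centres as C3 and C2 of 25) | CC1=C(C(=O)CC(=O)/C=C/c2ccc(OCc3ccccc3)c(OC)c2)[C@H](c2cc(OCc3ccccc3)cc(OCc3ccccc3)c2)[C@@H](c2ccc(OCc3ccccc3)c(OC)c2)O1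
A2 | alternative 1 | tetra-O-benzyl bisisorhapontigenin B with free C4 hydroxyl | COc1cc(/C=C/c2cc(O)c3c(c2)O[C@H](c2ccc(OCc4ccccc4)c(OC)c2)[C@H]3c2cc(OCc4ccccc4)cc(OCc4ccccc4)c2)ccc1OCc1ccccc1
A3 | alternative 2 | N-acyloxyphthalimide ester of 2-[4-(benzyloxy)-3-methoxyphenyl]-3-[3,5-bis(benzyloxy)phenyl]-3-[4-chloro-2,6-bis(methoxymethoxy)phenyl]propanoic acid (C3 as in 25, C2 unspecified) | O=C(ON1C(=O)c2ccccc2C1=O)C(c1ccc(OCc2ccccc2)c(OC)c1)[C@H](c1c(OCOC)cc(Cl)cc1OCOC)c1cc(OCc2ccccc2)cc(OCc2ccccc2)c1
A4 | alternative 2 | (2S,3S)-2-[4-(benzyloxy)-3-methoxyphenyl]-3-[3,5-bis(benzyloxy)phenyl]-6-chloro-4-(methoxymethoxy)-2,3-dihydro-1-benzofuran | Clc1cc(OCOC)c2c(c1)O[C@H](c1ccc(OCc3ccccc3)c(OC)c1)[C@H]2c1cc(OCc3ccccc3)cc(OCc3ccccc3)c1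
A5 | alternative 3 | (2S)-5-(benzyloxy)-2-[4-(benzyloxy)-3-methoxyphenyl]-4-oxochroman-7-yl trifluoromethanesulfonate | O=C1C[C@@H](c2ccc(OCc3ccccc3)c(OC)c2)Oc2cc(OS(=O)(=O)C(F)(F)F)cc(OCc3ccccc3)c12
A6 | alternative 3 | methyl trans-4-(benzyloxy)-2-[4-(benzyloxy)-3-methoxyphenyl]-6-(trifluoromethanesulfonyloxy)-2,3-dihydro-1-benzofuran-3-carboxylate | FC(F)(F)S(=O)(=O)Oc1cc(OCc2ccccc2)c2c(c1)O[C@H](c1ccc(OCc3ccccc3)c(OC)c1)[C@H]2C(=O)OC
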